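**Atom numbering used throughout (target atoms):** carbocycle C1–C10; C11(=C13H2)–C12(=O) is the lactone side chain on C7; C14 is the CH2O on C10; C15 is the methyl on C4. In bicyclic intermediates ring A = C1, C6, C7, C8, C9, C10 and ring B = C1–C6.

## Analysis of the target

Target 37 is a germacranolide: a ten-membered carbocycle (C1–C10) with two ring-cis trisubstituted alkenes (Z C1=C10 carrying C14H2–O-isovalerate, Z C4=C5 carrying C15), trans-fused across C6–C7 to an α-methylene-γ-butyrolactone. The four contiguous stereocentres are 6R, 7R, 8S, 9R. H6 and H7 are anti; once a C1–C6 bond is imagined, the C7 side chain, O8 and O9 all lie on one face of ring A. Sensitive groups are the α-methylene lactone (Michael acceptor, base-labile), two allylic esters, the cis-vicinal C8-hydroxy/C9-acetoxy pair (acyl migration) and a free C8 hydroxyl that could translactonise. The difficulties are the medium ring with two Z alkenes, three oxygens (O8, O9, O14) that must end differently substituted, and the near-equivalence of C7 and C10 in any ring A precursor, which differ only through a remote methyl group. The strategy rests on C1 and C6: C6 is oxygenated and C1 belongs to the C1=C10 alkene, so a C1–C6 bond gives a decalin whose ring B holds the Z C4=C5 bond in a cyclohexene. A C1–C6 epoxide next to a C10 ketone is then the retron of an Eschenmoser–Tanabe fragmentation to the C6 ketone and a C1≡C10 alkyne, which later takes up C14.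

## Retrosynthetic reasoning

**37 ⇒ 34.** The C8 ether, the C9 acetate and the C14 isovalerate are cut last (36, 35, 34). Freeing O8 only in the final step keeps it from taking the acetyl group or the lactone carbonyl; the primary O14 is acylated before the secondary O9, so no further protecting group is needed.

**34 ⇒ 28.** The C11=C13 bond is cut back to the saturated lactone 30 (via 33), and the C12–O6 bond back to diol 28 (via lactol 29). Strong base is needed for the methylenation, so it must precede all esters; O9 and O14 are held as one acetal (27).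

**26 ⇒ 23.** The C10–C14 bond is cut to vinyl iodide 25, stannane 24 and alkyne 23. A ring alkyne can only give the ring-cis alkene on syn addition, and the free propargylic O9 steers tin to C10.

**23 ⇒ 22.** The C6–H bond is cut to enynone 22. Reduction removes the epimerisable, conjugate-acceptor ketone before palladium chemistry.

**22 ⇒ 20 (key).** The C1–C6 bond is re-formed: 22 becomes epoxy ketone 20 (through hydrazone 21). This is the only place where a ten-membered ring can be traded for two six-membered rings with C6 oxygenated and C1/C10 unsaturated. Nothing stereochemical is demanded of the fragmentation, because either epoxide face serves.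

**20 ⇒ 18.** The epoxide C–O bonds are cut to dienone 19, and the C10 carbonyl to the dienylic alcohol in diol 18. C10 is kept as an alcohol through the middle of the route so that C7 and C9 are never α or γ to a ketone under base.

**18 ⇒ 14.** O8 (4-methoxybenzyl) and O12 (silyl) in 17, 16 and 15 come from reduction of the cis-fused lactone 14. The lactone distinguishes O8 from O9 and proves the cis relation of C11 and O8.

**14 ⇒ 9.** The C7–H bond is cut to butenolide 13, the C7=C11 and C12–O8 bonds to α-hydroxy enone 11 (via 12), then back through 10 to triol 9. Reduction of a fused butenolide gives the cis ring fusion, so C7 is set from C8 without external control; the intramolecular olefination can only reach C7, which settles the C7/C10 near-equivalence.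

**9 ⇒ 6.** The C8–O and C9–O bonds are cut to dienol 7, and the C10–H bond to achiral trienone ketal 6. A hydroxyl-directed osmylation is chosen because an undirected one would prefer the electron-rich ring B diene; the single stereocentre of 7 comes from a catalytic enantioselective ketone reduction.

**6 ⇒ 1 + 2.** The ring B alkene is moved back out of conjugation (5), the dienone is re-aromatised (4), and the C1–C2 and C5–C6 bonds are cut to 1 and 2. The C1=C6 double bond is thus inherited from an arene rather than made by a dehydrogenation that could aromatise ring B. The ketal/ketone pair of 5 separates C7 from C10 from the outset.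

## Alternatives that were turned down

**Alternative 1:** Disconnection of C7–C8 with ring contraction. A thirteen-membered keto ether A1 (O bridging C8 and C13, C7=C11 in the ring) would be enolised at C9 toward C8 as a boron enolate and undergo a [2,3]-Wittig shift to the α-hydroxy ketone A2. This would form C7–C8, the C8 hydroxyl and the C11=C13 methylene in one step.
- For: two stereocentres and the exocyclic methylene arise together, and the ring closed by conventional means is the easier thirteen-membered one.
- Against: the C7/C8 relationship depends on enolate geometry and on the conformation of a flexible macrocycle and cannot be predicted; [1,2]-shift and β-elimination of the α-alkoxy enolate compete; A2 still needs a cis-selective C9 ketone reduction inside a medium ring beside a hydride-sensitive ester; both Z alkenes must be made by open-chain olefinations.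
- Comparison: it is stronger on the methylene, which the chosen route installs in a separate step. The chosen route offers C7–C9 set on a six-membered ring by cyclic control and both alkene geometries fixed within rings.

**Alternative 2:** Disconnection of C2–C3. Slow addition of a strong amide base to seco bromide A3 would generate the sulfonyl-stabilised allylic carbanion at C3, which displaces the C2 allylic bromide to give ring sulfone A4.
- For: convergent, all stereocentres made in open-chain fragments, and this closure has the best precedent among germacrane ring formations; on precedent it is stronger than the chosen key step.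
- Against: a ten-membered ring is closed directly (high dilution, SN2′ and γ-alkylation as competitors); both Z-trisubstituted alkenes must be made and kept in open chains next to an allylic anion and an allylic halide; the sulfone must later be removed reductively beside a 1,5-diene and allylic ethers; four contiguous stereocentres need a long acyclic sequence.
- Comparison: the chosen route closes no medium ring and draws the Z C4=C5 geometry from a six-membered ring, at a comparable step count.

**Alternative 3:** Disconnection of C4–C9. The tertiary C9 alkoxide of cis-decalin mesylate A5 would fragment anti-periplanar (Wharton/Grob) with loss of the C5 mesylate to dienone A6, forming the C9 ketone and the Z C4=C5 bond.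
- For: heterolytic fragmentation to cyclodecadienes is closer to tested substrates than an epoxy ketone fragmentation with extra unsaturation, and the alkene geometry is stereospecific.
- Against: A5 needs three further stereocentres (quaternary C4, C5, tertiary C9) in one exact arrangement beside C6–C8; the C1=C10 alkene with C14 must already sit in the decalin; A6 needs a C9 reduction cis to O8 in the medium ring and can epimerise at C8; the exocyclic methylene unit must survive strong base.
- Comparison: the chosen route needs no temporary stereocentre (either epoxide face of 20 fragments), sets C9 early on a six-membered ring, and leaves an alkyne as the handle for C14.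

Key step: step 16

Remark: in step 4 the sense of induction is assigned by analogy with aryl alkyl ketones, the substituted C1 alkenyl arm being taken as the large group; if it proved opposite, the enantiomeric catalyst would be used.

## Route

Step 1
Reactants: 1 4,4-dimethoxycyclohexa-2,5-dien-1-one; 2 isoprene
Product: 4 4-methoxy-6-methyl-5,8-dihydronaphthalen-1-ol, via Diels–Alder adduct 3 (not isolated)
Conditions: TiCl2(OiPr)2 (10 mol %), (±)-1,1'-bi-2-naphthol (10 mol %), 4 Å MS, CH2Cl2, rt; then (±)-camphor-10-sulfonic acid (cat.), CH2Cl2, rt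
Reagents that add atoms: none
Why: Lewis-acid-catalysed Diels–Alder reaction of a quinone monoketal: the titanium-bound C10 carbonyl makes C6 the electrophilic terminus, so the more nucleophilic end of isoprene bonds there and the methyl ends on C4; acid then expels methanol from cis adduct 3 and tautomerises it to the p-methoxyphenol, so the adduct stereocentres do not matter and a racemic ligand suffices.

Step 2
Reactants: 4 4-methoxy-6-methyl-5,8-dihydronaphthalen-1-ol
Product: 5 4,4-dimethoxy-6-methyl-5,8-dihydronaphthalen-1(4H)-one
Conditions: PhI(OAc)2, MeOH, 0 °C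
Reagents that add atoms: methanol (CO)
Why: Oxidative dearomatisation of a p-methoxyphenol with a hypervalent iodine reagent; methanol adds at the methoxy-bearing carbon, which places the ketal on C7 and the ketone on C10 and leaves the C1=C6 bond in place without any dehydrogenation of ring B.

Step 3
Reactants: 5 4,4-dimethoxy-6-methyl-5,8-dihydronaphthalen-1(4H)-one
Product: 6 4,4-dimethoxy-6-methyl-7,8-dihydronaphthalen-1(4H)-one
Conditions: 1,8-diazabicyclo[5.4.0]undec-7-ene (0.2 equiv), CH2Cl2, rt
Reagents that add atoms: none
Why: Base-mediated isomerisation of a skipped diene into conjugation: only C5–H is both allylic and γ to the C10 carbonyl, so deprotonation there and reprotonation at C3 should give the linear C10(=O)–C1=C6–C5=C4 dienone as the thermodynamic product, before any stereocentre exists.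

Step 4
Reactants: 6 4,4-dimethoxy-6-methyl-7,8-dihydronaphthalen-1(4H)-one
Product: 7 (1S)-4,4-dimethoxy-6-methyl-1,4,7,8-tetrahydronaphthalen-1-ol
Conditions: (R)-1-methyl-3,3-diphenyltetrahydro-1H,3H-pyrrolo[1,2-c][1,3,2]oxazaborole (20 mol %), catecholborane, toluene, −78 °C
Reagents that add atoms: none
Why: Corey–Bakshi–Shibata reduction; the C10 carbonyl lies between a substituted (C1) and an unsubstituted (C9) alkenyl arm, which the catalyst should distinguish to set the C10 carbinol that relays absolute configuration to C8 and C9; catecholborane at low temperature avoids hydroboration of the diene.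

Step 5
Reactants: 7 (1S)-4,4-dimethoxy-6-methyl-1,4,7,8-tetrahydronaphthalen-1-ol
Product: 9 (1R,2R,3R)-4,4-dimethoxy-6-methyl-1,2,3,4,7,8-hexahydronaphthalene-1,2,3-triol (O8 O9 O10 all cis), via osmate ester 8 (not isolated)
Conditions: OsO4 (1.05 equiv), TMEDA (1.1 equiv), CH2Cl2, −78 °C; then ethylenediamine, CH2Cl2, rt
Reagents that add atoms: osmium tetroxide (O=[Os](=O)(=O)=O)
Why: Hydrogen-bond-directed syn-dihydroxylation of a cyclic allylic alcohol: the C10 hydroxyl should deliver the OsO4·TMEDA complex to the adjacent disubstituted C8=C9 bond on its own face, ahead of the tetrasubstituted C1=C6 and the remote C4=C5 bonds, so that O8, O9 and O10 end all cis; ligand exchange frees the triol without acid.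

Step 6
Reactants: 9 all-cis triol
Product: 10 9,10-O-isopropylidene acetal of 9 (C8 hydroxyl free)
Conditions: 2-methoxypropene, pyridinium p-toluenesulfonate (cat.), CH2Cl2, 0 °C
Reagents that add atoms: 2-methoxypropene (C=C(C)OC)
Why: Acetonide formation under equilibrating conditions; of the two cis-diol pairs the O9/O10 pair should be taken, because a dioxolane on O8/O9 would sit against a methoxy group of the C7 ketal, which leaves only the hindered C8 hydroxyl free.

Step 7
Reactants: 10 9,10-acetonide ketal
Product: 11 α-hydroxy enone (C7 ketone, C8 hydroxyl, 9,10-acetonide, ring B 1,3-diene)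
Conditions: 10% aq. oxalic acid on silica gel, CH2Cl2, rt
Reagents that add atoms: water (O)
Why: Hydrolysis of an alkene-conjugated dimethyl ketal, which should cleave far faster than a ring-fused acetonide under these mild conditions, unveiling the C7 ketone next to the only free hydroxyl.

Step 8
Reactants: 11 α-hydroxy enone
Product: 13 butenolide (C7=C11 and 12,8-olide with 9,10-acetonide), via acyl ylide 12 (not isolated)
Conditions: Ph3P=C=C=O, toluene, 80 °C
Reagents that add atoms: (triphenylphosphoranylidene)ketene (O=C=C=P(c1ccccc1)(c1ccccc1)c1ccccc1)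
Why: The ketenylidene phosphorane acylates the free C8 hydroxyl to give ester ylide 12, whose intramolecular Wittig reaction can only reach the adjacent C7 ketone (five-membered ring); this attaches C11–C12 to C7 and marks O8 as the lactone oxygen.

Step 9
Reactants: 13 butenolide
Product: 14 cis-fused 12,8-lactone (7-H; C11 O8 and O9 on one face)
Conditions: Cu(OAc)2 (5 mol %), 1,2-bis(diphenylphosphino)benzene (5 mol %), (MeO)2MeSiH, t-BuOH, toluene, rt
Reagents that add atoms: none
Why: Copper hydride conjugate reduction of a β-substituted butenolide; hydride should add to C7 from the face of H8, away from ring A carbon C9, which gives the cis ring fusion and hence C11 cis to O8 and O9; delivery to the fully substituted C1 (1,6-mode) is disfavoured and the diene is not a substrate.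

Step 10
Reactants: 14 cis-fused lactone
Product: 15 diol (C8 hydroxyl and C12 hydroxyl)
Conditions: LiBH4, THF, 0 °C to rt
Reagents that add atoms: none
Why: Lithium borohydride reduces the lactone to the 1,4-diol and leaves the acetonide and the diene untouched, freeing O8 and O12 as a secondary and a primary hydroxyl.

Step 11
Reactants: 15 diol
Product: 16 C12 tert-butyldiphenylsilyl ether
Conditions: t-BuPh2SiCl, imidazole, CH2Cl2, 0 °C
Reagents that add atoms: tert-butyl(chloro)diphenylsilane (CC(C)(C)[Si](Cl)(c1ccccc1)c1ccccc1)
Why: Selective silylation of the primary hydroxyl; the diphenyl silyl group is used because it must survive the acidic acetonide cleavage of step 13.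

Step 12
Reactants: 16 C12 silyl ether
Product: 17 C8 4-methoxybenzyl ether
Conditions: NaH, 4-methoxybenzyl chloride, Bu4NI (cat.), THF–DMF, 0 °C to rt
Reagents that add atoms: 4-methoxybenzyl chloride (COc1ccc(CCl)cc1)
Why: Williamson etherification of the one remaining hydroxyl; O8 is now distinguished from O9 for the rest of the synthesis.

Step 13
Reactants: 17 C8 4-methoxybenzyl ether
Product: 18 cis-9,10-diol
Conditions: AcOH–H2O–THF (3:1:1), 40 °C
Reagents that add atoms: none
Why: Acid hydrolysis of the acetonide under conditions that should leave the 4-methoxybenzyl and tert-butyldiphenylsilyl ethers intact.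

Step 14
Reactants: 18 cis-9,10-diol
Product: 19 α-hydroxy dienone (C10 ketone, C9 hydroxyl, C1=C6–C5=C4)
Conditions: MnO2 (activated), CH2Cl2, rt
Reagents that add atoms: none
Why: MnO2 oxidises only the dienylic C10 hydroxyl; the non-allylic C9 hydroxyl should remain.

Step 15
Reactants: 19 α-hydroxy dienone
Product: 20 epoxy ketone (C1–C6 epoxide anti to the C7 side chain)
Conditions: 30% H2O2, NaOH (0.3 equiv), MeOH, 0 °C
Reagents that add atoms: hydrogen peroxide (OO)
Why: Weitz–Scheffer epoxidation: hydroperoxide adds to C6, the β-carbon of the dienone, and the enolate closes at C1, so the C4=C5 bond is kept; attack should come anti to the C7 side chain, but either epoxide face serves the next step.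

Step 16
Reactants: 20 epoxy ketone
Product: 22 ten-membered enynone (C6 ketone, Z C4=C5, C1≡C10, C9 hydroxyl, C8 4-methoxybenzyl ether, C7 2-silyloxyethyl), via tosylhydrazone 21 (not isolated)
Conditions: TsNHNH2, AcOH–CH2Cl2 (1:2), −20 °C to rt
Reagents that add atoms: none
Why: Eschenmoser–Tanabe fragmentation: p-toluenesulfonylhydrazide condenses with the only ketone (C10) to give 21, whose hydrazone nitrogen pushes electrons through C10 so that the C1–O bond of the epoxide opens to an azoalkene (C10=C1) and a C6 alkoxide. The alkoxide collapses to the C6 ketone while the C1–C6 bond breaks and N2 and p-toluenesulfinate leave, which leaves the C1≡C10 triple bond. The closest known reaction type is the fragmentation of bicyclic α,β-epoxy ketones with the epoxide on the ring fusion, which gives medium- and large-ring alkynones. The ten-membered ring is not closed by bond formation: it appears by cleavage of the bond shared by ring A and ring B (ring expansion), so no cyclisation penalty is paid. No stereocentre is formed; C7, C8 and C9 are spectators and the Z C4=C5 bond is inherited from ring B. The step needs hydrazone formation at C10 to outrun acid opening of the tertiary allylic C6–O bond, which the weak acid and low temperature should secure. It also needs the new C6 ketone not to enolise toward C7, which the saturated C11–C12 chain and the mildly acidic medium should secure; conjugation of that ketone with C4=C5 adds driving force.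

Step 17
Reactants: 22 ten-membered enynone
Product: 23 6R allylic alcohol (C6 and C9 hydroxyls free)
Conditions: NaBH4, CeCl3·7H2O, MeOH, −78 °C
Reagents that add atoms: none
Why: Luche 1,2-reduction of the enone; attack from the ring periphery should give the 6R alcohol needed for a trans C6–C7 lactone, though this facial preference cannot be argued with certainty; the reduction also removes the epimerisable ketone next to C7.

Step 18
Reactants: 23 6R allylic alcohol
Product: 24 C10 tributylstannyl alkene (ring-cis C1=C10)
Conditions: Bu3SnH, PdCl2(PPh3)2 (5 mol %), THF, 0 °C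
Reagents that add atoms: tributyltin hydride (CCCC[SnH](CCCC)CCCC)
Why: Palladium-catalysed syn-hydrostannation; the free propargylic C9 hydroxyl should direct tin to the proximal carbon C10 and hydrogen to C1, and syn addition to a ring alkyne can only give the ring-cis alkene.

Step 19
Reactants: 24 C10 stannane
Product: 25 C10 iodide
Conditions: I2, CH2Cl2, 0 °C
Reagents that add atoms: iodine (II)
Why: Iododestannylation, which proceeds with retention of alkene geometry and is much faster than any reaction of iodine with the other alkenes.

Step 20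
Reactants: 25 C10 iodide
Product: 26 C14 alcohol (C6 C9 and C14 hydroxyls free)
Conditions: Bu3SnCH2OH, Pd(PPh3)4 (10 mol %), 1,4-dioxane, 90 °C
Reagents that add atoms: (tributylstannyl)methanol (CCCC[Sn](CO)(CCCC)CCCC)
Why: Stille coupling with a hydroxymethyl stannane puts C14 on C10 with retention of geometry; free hydroxyls are tolerated.

Step 21
Reactants: 26 triol
Product: 27 9,14-O-isopropylidene acetal (C6 hydroxyl free)
Conditions: 2,2-dimethoxypropane, pyridinium p-toluenesulfonate (cat.), CH2Cl2, rt
Reagents that add atoms: 2,2-dimethoxypropane (COC(C)(C)OC)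
Why: Only the O9/O14 1,3-diol can close to a cyclic acetal (six-membered), which shields both oxygens from the base of step 24 and keeps them apart from O6.

Step 22
Reactants: 27 9,14-acetonide
Product: 28 diol (C6 hydroxyl and C12 hydroxyl)
Conditions: Bu4NF, THF, 0 °C to rt
Reagents that add atoms: none
Why: Fluoride cleavage of the silyl ether frees the primary C12 hydroxyl; acetal and 4-methoxybenzyl ether are stable.

Step 23
Reactants: 28 diol
Product: 30 saturated 12,6-lactone (trans-fused), via lactol 29 (not isolated)
Conditions: 2,2,6,6-tetramethylpiperidin-1-oxyl (20 mol %), PhI(OAc)2, CH2Cl2, rt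
Reagents that add atoms: none
Why: Nitroxyl-catalysed oxidation takes the primary alcohol to the aldehyde, which closes with the C6 hydroxyl to lactol 29 and is oxidised on to the γ-lactone; with 6R the lactone is trans-fused as in the target.

Step 24
Reactants: 30 saturated lactone
Product: 33 α-methylene lactone, via Mannich base 31 (not isolated), via ammonium iodide 32 (not isolated)
Conditions: LiN(iPr)2, THF, −78 °C; CH2=NMe2+ I−, −78 °C to rt; MeI, MeOH; NaHCO3 (aq), CH2Cl2
Reagents that add atoms: dimethyl(methylene)ammonium iodide (C=[N+](C)C.[I-])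
Why: α-Methylenation of a lactone through its lithium enolate, Mannich reaction, quaternisation and elimination; no ester or free hydroxyl is present at this stage.

Step 25
Reactants: 33 α-methylene lactone
Product: 34 diol (C9 and C14 hydroxyls)
Conditions: AcOH–H2O–THF (3:1:1), 40 °C
Reagents that add atoms: none
Why: Mild acid hydrolysis of the acetonide; the α-methylene lactone and the 4-methoxybenzyl ether should be stable.

Step 26
Reactants: 34 diol
Product: 35 C14 isovalerate
Conditions: isovaleryl chloride, 2,4,6-collidine, CH2Cl2, −78 to −40 °C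
Reagents that add atoms: isovaleryl chloride (CC(C)CC(=O)Cl)
Why: Low-temperature acylation distinguishes the primary allylic C14 hydroxyl from the hindered secondary C9 hydroxyl.

Step 27
Reactants: 35 C14 isovalerate
Product: 36 C9 acetate
Conditions: Ac2O, pyridine, 4-(dimethylamino)pyridine (cat.), CH2Cl2, 0 °C
Reagents that add atoms: acetic anhydride (CC(=O)OC(C)=O)
Why: Acetylation of the remaining hydroxyl with nucleophilic catalysis.

Step 28
Reactants: 36 C9 acetate
Product: 37 target CNP0603244.1
Conditions: 2,3-dichloro-5,6-dicyano-1,4-benzoquinone, CH2Cl2–pH 7 buffer, 0 °C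
Reagents that add atoms: none
Why: Oxidative cleavage of the 4-methoxybenzyl ether under buffered conditions frees the C8 hydroxyl last, which limits acetyl migration from O9 and translactonisation.

## Compound list

1 | 4,4-dimethoxycyclohexa-2,5-dien-1-one | COC1(OC)C=CC(=O)C=C1 | starting material
2 | isoprene | C=CC(C)=C | starting material
3 | cis-4,4-dimethoxy-6-methyl-4a,5,8,8a-tetrahydronaphthalen-1(4H)-one (racemic) | COC1(OC)C=CC(=O)[C@H]2CC=C(C)C[C@@H]12 | intermediate
4 | 4-methoxy-6-methyl-5,8-dihydronaphthalen-1-ol | COc1ccc(O)c2CC=C(C)Cc12 | intermediate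
5 | 4,4-dimethoxy-6-methyl-5,8-dihydronaphthalen-1(4H)-one | COC1(OC)C=CC(=O)C2=C1CC(C)=CC2 | intermediate
6 | 4,4-dimethoxy-6-methyl-7,8-dihydronaphthalen-1(4H)-one | COC1(OC)C=CC(=O)C2=C1C=C(C)CC2 | intermediate
7 | (1S)-4,4-dimethoxy-6-methyl-1,4,7,8-tetrahydronaphthalen-1-ol | O[C@H]1C=CC(OC)(OC)C2=C1CCC(C)=C2 | intermediate
8 | cyclic O8,O9-osmate ester of 9 (hexavalent osmium, TMEDA-bound) | O[C@H]1[C@H]3O[Os](=O)(=O)O[C@H]3C(OC)(OC)C2=C1CCC(C)=C2.CN(C)CCN(C)C | intermediate
9 | (1R,2R,3R)-4,4-dimethoxy-6-methyl-1,2,3,4,7,8-hexahydronaphthalene-1,2,3-triol | O[C@H]1[C@@H](O)[C@@H](O)C(OC)(OC)C2=C1CCC(C)=C2 | intermediate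
10 | 9,10-O-isopropylidene acetal of 9 (C8 hydroxyl free) | CC1(C)O[C@H]2[C@@H](O1)[C@@H](O)C(OC)(OC)C3=C2CCC(C)=C3 | intermediate
11 | α-hydroxy enone (C7 ketone, C8 hydroxyl, 9,10-acetonide) | CC1(C)O[C@H]2[C@@H](O1)[C@@H](O)C(=O)C3=C2CCC(C)=C3 | intermediate
12 | O8-(triphenylphosphoranylidene)acetate of 11 | CC1(C)O[C@H]2[C@@H](O1)[C@@H](OC(=O)C=P(c4ccccc4)(c4ccccc4)c4ccccc4)C(=O)C3=C2CCC(C)=C3 | intermediate
13 | butenolide (C7=C11, 12,8-olide, 9,10-acetonide) | CC1(C)O[C@H]2[C@@H](O1)[C@H]4OC(=O)C=C4C3=C2CCC(C)=C3 | intermediate
14 | cis-fused saturated 12,8-lactone | CC1(C)O[C@H]2[C@@H](O1)[C@H]4OC(=O)C[C@H]4C3=C2CCC(C)=C3 | intermediate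
15 | diol (C8 hydroxyl, C7 2-hydroxyethyl, 9,10-acetonide) | CC1(C)O[C@H]2[C@@H](O1)[C@@H](O)[C@@H](CCO)C3=C2CCC(C)=C3 | intermediate
16 | C12 tert-butyldiphenylsilyl ether of 15 | CC1(C)O[C@H]2[C@@H](O1)[C@@H](O)[C@@H](CCO[Si](c4ccccc4)(c4ccccc4)C(C)(C)C)C3=C2CCC(C)=C3 | intermediate
17 | C8 4-methoxybenzyl ether of 16 | CC1(C)O[C@H]2[C@@H](O1)[C@@H](OCc5ccc(OC)cc5)[C@@H](CCO[Si](c4ccccc4)(c4ccccc4)C(C)(C)C)C3=C2CCC(C)=C3 | intermediate
18 | cis-9,10-diol | O[C@H]1[C@@H](O)[C@@H](OCc5ccc(OC)cc5)[C@@H](CCO[Si](c4ccccc4)(c4ccccc4)C(C)(C)C)C2=C1CCC(C)=C2 | intermediate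
19 | α-hydroxy dienone | O=C1[C@@H](O)[C@@H](OCc5ccc(OC)cc5)[C@@H](CCO[Si](c4ccccc4)(c4ccccc4)C(C)(C)C)C2=C1CCC(C)=C2 | intermediate
20 | bicyclic α,β-epoxy ketone (key-step precursor) | O=C1[C@@H](O)[C@@H](OCc4ccc(OC)cc4)[C@@H](CCO[Si](c5ccccc5)(c5ccccc5)C(C)(C)C)[C@@]23O[C@]13CCC(C)=C2 | intermediate
21 | tosylhydrazone of 20 | Cc1ccc(cc1)S(=O)(=O)NN=C1[C@@H](O)[C@@H](OCc4ccc(OC)cc4)[C@@H](CCO[Si](c5ccccc5)(c5ccccc5)C(C)(C)C)[C@@]23O[C@]13CCC(C)=C2 | intermediate
22 | ten-membered enynone (key-step product) | O=C1/C=C(/C)CCC#C[C@@H](O)[C@@H](OCc2ccc(OC)cc2)[C@H]1CCO[Si](c3ccccc3)(c3ccccc3)C(C)(C)C | intermediate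
23 | 6R allylic alcohol | O[C@@H]1/C=C(/C)CCC#C[C@@H](O)[C@@H](OCc2ccc(OC)cc2)[C@H]1CCO[Si](c3ccccc3)(c3ccccc3)C(C)(C)C | intermediate
24 | C10 tributylstannyl alkene | O[C@@H]1/C=C(/C)CC/C=C(/[Sn](CCCC)(CCCC)CCCC)[C@@H](O)[C@@H](OCc2ccc(OC)cc2)[C@H]1CCO[Si](c3ccccc3)(c3ccccc3)C(C)(C)C | intermediate
25 | C10 iodide | O[C@@H]1/C=C(/C)CC/C=C(/I)[C@@H](O)[C@@H](OCc2ccc(OC)cc2)[C@H]1CCO[Si](c3ccccc3)(c3ccccc3)C(C)(C)C | intermediate
26 | C14 alcohol (triol) | O[C@@H]1/C=C(/C)CC/C=C(/CO)[C@@H](O)[C@@H](OCc2ccc(OC)cc2)[C@H]1CCO[Si](c3ccccc3)(c3ccccc3)C(C)(C)C | intermediate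
27 | 9,14-O-isopropylidene acetal | O[C@@H]1/C=C(/C)CC/C=C2/COC(C)(C)O[C@H]2[C@@H](OCc3ccc(OC)cc3)[C@H]1CCO[Si](c4ccccc4)(c4ccccc4)C(C)(C)C | intermediate
28 | diol (C6 and C12 hydroxyls) | O[C@@H]1/C=C(/C)CC/C=C2/COC(C)(C)O[C@H]2[C@@H](OCc3ccc(OC)cc3)[C@H]1CCO | intermediate
29 | lactol (C12 epimers) | C1C(O)O[C@@H]2/C=C(/C)CC/C=C3/COC(C)(C)O[C@H]3[C@@H](OCc4ccc(OC)cc4)[C@@H]12 | intermediate
30 | saturated trans-fused 12,6-lactone | C1C(=O)O[C@@H]2/C=C(/C)CC/C=C3/COC(C)(C)O[C@H]3[C@@H](OCc4ccc(OC)cc4)[C@@H]12 | intermediate
31 | C11 dimethylaminomethyl lactone (C11 epimers) | CN(C)CC1C(=O)O[C@@H]2/C=C(/C)CC/C=C3/COC(C)(C)O[C@H]3[C@@H](OCc4ccc(OC)cc4)[C@@H]12 | intermediate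
32 | trimethylammonium iodide of 31 | C[N+](C)(C)CC1C(=O)O[C@@H]2/C=C(/C)CC/C=C3/COC(C)(C)O[C@H]3[C@@H](OCc4ccc(OC)cc4)[C@@H]12.[I-] | intermediate
33 | α-methylene lactone (9,14-acetonide, C8 4-methoxybenzyl ether) | C=C1C(=O)O[C@@H]2/C=C(/C)CC/C=C3/COC(C)(C)O[C@H]3[C@@H](OCc4ccc(OC)cc4)[C@@H]12 | intermediate
34 | C9,C14 diol | C=C1C(=O)O[C@@H]2/C=C(/C)CC/C=C(/CO)[C@@H](O)[C@@H](OCc3ccc(OC)cc3)[C@@H]12 | intermediate
35 | C14 isovalerate | C=C1C(=O)O[C@@H]2/C=C(/C)CC/C=C(/COC(=O)CC(C)C)[C@@H](O)[C@@H](OCc3ccc(OC)cc3)[C@@H]12 | intermediate
36 | C9 acetate | C=C1C(=O)O[C@@H]2/C=C(/C)CC/C=C(/COC(=O)CC(C)C)[C@@H](OC(C)=O)[C@@H](OCc3ccc(OC)cc3)[C@@H]12 | intermediate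
37 | CNP0603244.1 (6R,7R,8S,9R) | C=C1C(=O)O[C@@H]2/C=C(/C)CC/C=C(/COC(=O)CC(C)C)[C@@H](OC(C)=O)[C@@H](O)[C@@H]12 | target

## Step count and least certain steps

Total: 28 steps from 1 and 2. Longest linear sequence: 28 steps (the route is fully linear).

**Step 16 (key step).** The tertiary, allylic C6–O bond of the epoxide may open under acid before the hindered C10 ketone has formed its hydrazone, leading to solvolysis or rearrangement instead of fragmentation. Fallback: from 20, condensation with 1-amino-trans-2,3-diphenylaziridine gives the N-aziridinyl imine F1, which fragments on gentle heating in toluene under neutral conditions (loss of stilbene and nitrogen) and returns to the route at 22.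

**Step 5.** Loss of chemoselectivity: undirected osmylation of the electron-rich diene terminus C4=C5 may compete with the hydroxyl-directed delivery to C8=C9. Fallback: from 7, the ring B diene is first bound as its tricarbonyliron complex F2 (Fe2(CO)9, Et2O); the same directed dihydroxylation then gives the complexed triol F3, and decomplexation with trimethylamine N-oxide returns to 9.

**Step 6.** Wrong acetal regiochemistry or acetal migration: the dioxolane may form on O8/O9 and leave O10 free. Fallback: from 9, the ketal is hydrolysed first to the triol enone F4; intermolecular Wittig olefination of the C7 ketone with ethyl (triphenylphosphoranylidene)acetate is followed by lactonisation, which is expected to take the adjacent O8 (five-membered ring), giving the butenolide diol F5; its only remaining cis-diol is then protected as the acetonide, returning at 13.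

**Step 15.** Oxidative cleavage or epimerisation of the free α-ketol under alkaline peroxide, epimerisation at C7 through the extended enolate, or attack at C4 instead of C6. Fallback: from 19, the C9 hydroxyl is masked as its triethylsilyl ether F6, epoxidation is run with anhydrous t-BuOOH and benzyltrimethylammonium hydroxide to give the silyl-protected epoxy ketone F7, and HF·pyridine removes the silyl group, returning at 20.

**Step 17.** Poor facial selectivity at C6 in a flexible medium ring, giving the 6S alcohol and hence a cis lactone. Fallback: from 22, substrate control is replaced by reagent control, a Corey–Bakshi–Shibata reduction with the oxazaborolidine enantiomer that delivers hydride to the required face; this makes no new compound (F0) and returns at 23.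

**Step 18.** Wrong regiochemistry: tin may go to the less hindered C1 instead of C10. Fallback: from 23, palladium hydride addition is replaced by molybdenum-catalysed stannylmetalation (Mo(CO)3(CNtBu)3, Bu3SnH), where regiochemistry is set by the propargylic oxygen rather than by sterics; this makes no new compound (F0) and returns at 24.

## Further compounds

F1 | step 16 | N-(trans-2,3-diphenylaziridin-1-yl)imine of 20 (diastereomer mixture) | C1(=NN4[C@H](c5ccccc5)[C@H]4c5ccccc5)[C@@H](O)[C@@H](OCc6ccc(OC)cc6)[C@@H](CCO[Si](c7ccccc7)(c7ccccc7)C(C)(C)C)[C@@]23O[C@]13CCC(C)=C2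
F2 | step 5 | tricarbonyl(η4-C1=C6–C5=C4)iron complex of dienol 7 | O[C@H]1C=CC(OC)(OC)C2=C1CCC(C)=C2.[Fe].[C-]#[O+].[C-]#[O+].[C-]#[O+]
F3 | step 5 | tricarbonyliron complex of triol 9 | O[C@H]1[C@@H](O)[C@@H](O)C(OC)(OC)C2=C1CCC(C)=C2.[Fe].[C-]#[O+].[C-]#[O+].[C-]#[O+]
F4 | step 6 | triol enone (C7 ketone, O8 O9 O10 free) | O[C@H]1[C@@H](O)[C@@H](O)C(=O)C2=C1CCC(C)=C2
F5 | step 6 | butenolide 9,10-diol | O[C@H]1[C@@H](O)[C@H]4OC(=O)C=C4C2=C1CCC(C)=C2
F6 | step 15 | C9 triethylsilyl ether of dienone 19 | O=C1[C@@H](O[Si](CC)(CC)CC)[C@@H](OCc5ccc(OC)cc5)[C@@H](CCO[Si](c4ccccc4)(c4ccccc4)C(C)(C)C)C2=C1CCC(C)=C2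
F7 | step 15 | C9 triethylsilyl ether of epoxy ketone 20 | O=C1[C@@H](O[Si](CC)(CC)CC)[C@@H](OCc4ccc(OC)cc4)[C@@H](CCO[Si](c5ccccc5)(c5ccccc5)C(C)(C)C)[C@@]23O[C@]13CCC(C)=C2
F0 | step 17 | none | none
F0 | step 18 | none | none
A1 | alternative 1 | thirteen-membered keto ether (C7=C11 geometry left open) | CC(C)(C)[Si](C)(C)O[C@@H]1/C=C(/C)CC/C=C(/COC(=O)CC(C)C)C(=O)COCC(CO[Si](C)(C)C(C)(C)C)=C1
A2 | alternative 1 | ten-membered α-hydroxy ketone | CC(C)(C)[Si](C)(C)O[C@@H]1/C=C(/C)CC/C=C(/COC(=O)CC(C)C)C(=O)[C@@H](O)[C@H]1C(=C)CO[Si](C)(C)C(C)(C)C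
A3 | alternative 2 | seco allylic bromide with C3 phenylsulfonyl | BrC/C=C(/COCc1ccc(OC)cc1)[C@@H](O[Si](CC)(CC)CC)[C@@H](OCc1ccc(OC)cc1)[C@H]([C@H](O[Si](C)(C)C(C)(C)C)/C=C(/C)CS(=O)(=O)c1ccccc1)C(=C)CO[Si](C)(C)C(C)(C)C
A4 | alternative 2 | ten-membered ring with C3 sulfone | CC(C)(C)[Si](C)(C)O[C@@H]1/C=C(/C)[C@@H](S(=O)(=O)c2ccccc2)C/C=C(/COCc2ccc(OC)cc2)[C@@H](O[Si](CC)(CC)CC)[C@@H](OCc2ccc(OC)cc2)[C@H]1C(=C)CO[Si](C)(C)C(C)(C)C
A5 | alternative 3 | cis-decalin C5 mesylate with tertiary C9 hydroxyl | CC(C)(C)[Si](C)(C)O[C@@H]1[C@@H](OS(C)(=O)=O)[C@@]2(C)CCC=C(COCc3ccc(OC)cc3)[C@@]2(O)[C@@H](OCc3ccc(OC)cc3)[C@H]1C(=C)CO[Si](C)(C)C(C)(C)C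
A6 | alternative 3 | ten-membered dienone with C9 ketone | CC(C)(C)[Si](C)(C)O[C@@H]1/C=C(/C)CC/C=C(/COCc2ccc(OC)cc2)C(=O)[C@@H](OCc2ccc(OC)cc2)[C@H]1C(=C)CO[Si](C)(C)C(C)(C)C
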